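Over the 5.0 h this flask was to stand, with 0.10 M of Q and 1.0 mM of Z, I wanted to know how long its chains became.

| flask | Q | Z | remark | time |
|---|---|---|---|---|
| dawn | 0.10 M | 0.67 mM | run made earlier |  |
| noon | 0.10 M | 1.5 mM | run made earlier |  |
| flask | 0.10 M | 1.0 mM |  | 5.0 h |

| run | time / h | J / % | Q / % |
|---|---|---|---|
| dawn | 0.417 | 21.0 | 67.6 |
| dawn | 0.667 | 26.9 | 56.8 |
| dawn | 1.00 | 34.4 | 45.6 |
| dawn | 1.33 | 38.7 | 37.2 |
| dawn | 2.00 | 42.1 | 26.6 |
| dawn | 3.00 | 45.6 | 16.3 |
| dawn | 5.00 | 44.5 | 9.6 |
| noon | 0.250 | 25.3 | 68.0 |
| noon | 0.833 | 53.9 | 29.5 |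
| noon | 1.33 | 61.0 | 20.1 |
| noon | 2.00 | 63.5 | 14.9 |
| noon | 3.00 | 60.9 | 13.1 |
| noon | 4.00 | 59.2 | 10.9 |
| noon | 5.00 | 55.5 | 11.6 |

(readings scatter by 1 percentage point)

- whether the average number of monomer units in a chain (chains begun, living or dead) reaches 40 by 5.0 h (no / yes)
- average number of monomer units in a chain (chains begun, living or dead) at 5.0 h

- the average divides the monomer in chains by the number of chains begun, living and dead together
- the earlier runs were read with a standard deviation of 1 percentage point
- the earlier runs do not show the number of chains; that part of a forecast is a guess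

I began with the end state. The charge ratio n is 100: the units of Q charged for each Z charged, c(Q) over c(Z) at the start. If each Z begins one chain and Z is used up, the length, the number-average degree of polymerisation, is n times the share of the charged Q that stands in J. So I needed J at the end. The noon readings had been falling since 63.5% at 2.00 h, so I took the end readings and not the peaks: 44.5% at dawn and 55.5% at noon, both at 5.00 h. Interpolating along the Z charge gave 48.9% for this flask, and n turned that into a length of 48.9, more than the 40 wanted, so I answered yes. The weak link was one chain per Z, which the readings do not show.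

The forecast said yes, with 50 in a range of 30 to 75: “Guessing one chain per Z gives about 1 mM”. The flask gave yes and 52.0.

    Q + Z → G + J (k = 150 M⁻¹ h⁻¹)
    Q + G → J + G, rate k2*[G]*[Q] (k = 1500 M⁻¹ h⁻¹)
    J + G → Q + G, rate k3*[G] as long as [J] is above zero (k = 22.0 h⁻¹)
    Q → E (k = 0.300 h⁻¹)
    G + Q → X (k = 12.0 M⁻¹ h⁻¹)

The first step begins one chain with each Z, and this flask held 0% of its Z at 5.00 h, so n times its 52.0% of J gives 52.0. In this flask, each step taken net, J was made 3.23 times as fast as it was used up at 0.666 h, so it was made faster than it was used up, but at 5.00 h the same ratio was 0.658, so it was then made slower than it was used up. The noon run has n of 66.7, and with one chain per Z its reading of 55.5% of J at 5.00 h gives an estimated length of 37.0, less than 40.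

The earlier runs and the new flask are simulated from invented constants, noise included.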